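The rate constants are invented; the run is a simulation.

If target comes out of intermediate B by a first-order step, I reasoned, then what a vessel does to target should show in the age of B inside it.

| flask | starting material | capture agent | time | remark |
|---|---|---|---|---|
| north-west | 20 mM | 1.00 mM | 2.5 h | a closed flask charged with all of it at once and left for 2.5 h |
| west | 20 mM | 1.00 mM |  | a single well-mixed tank run continuously and read at steady state, 2.5 h in it on average |
| north-east | 20 mM | 1.00 mM | 2.5 h | plug flow through a tube for 2.5 h, no back-mixing |
| south-west | 20 mM (fed, over 1.25 h) | 1.00 mM | 2.5 h | a stirred flask in which starting material is dosed at a steady rate over 1.25 h without added volume, worked up at 2.5 h |

    starting material ⇌ side product (K1 = 0.21, k1 = 0.013 min⁻¹)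
    starting material → intermediate A (k2 = 0.0022 min⁻¹)
    intermediate A → intermediate B (k3 = 0.039 min⁻¹)
    intermediate B → target (k4 = 0.0027 min⁻¹)
    intermediate A → decomposed reagent (k5 = 0.018 min⁻¹)
    capture agent + intermediate A → trapped intermediate (k6 = 13 M⁻¹ min⁻¹)

* the set-up with the highest share of target in all that became target or side product or trapped intermediate, at the outlet or at the end ("none" if the first two lie within 2 percentage points) (north-west / west / north-east / south-west / none)
* share of target in all that became target or side product or trapped intermediate, at the outlet or at the end, north-west
* share of target in all that became target or side product or trapped intermediate, at the outlet or at the end, west
* share of target in all that became target or side product or trapped intermediate, at the outlet or at the end, north-east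
* share of target in all that became target or side product or trapped intermediate, at the outlet or at the end, south-west

- the stated concentrations are those of everything mixed, before any reaction; amounts are the same in each set-up
- the feed brings no volume worth counting
- run time (north-west): 2.5 h

I carried one quantity, target per B: the amount of target divided by the amount of intermediate B standing beside it. In the tank at steady state, target leaves as fast as B makes it, so the ratio is the rate constant of the last step, 0.0027 min⁻¹, times the mean residence time, 0.405. I then solved the other end, the vessels with no back-mixing. By step 4, B lives 6.17 h on average, longer than the run, so as an approximation I neglected its draining. The ratio there is then, as an estimate, 0.0027 min⁻¹ times the mean age of the B present.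

| vessel | time multiplying the last rate constant | target per B |
|---|---|---|
| west | 2.5 h | 0.405 |
| north-west, north-east | 1.25 h | 0.203 |
| south-west | 0.938 h | 0.152 |

I read the table from the top. The tank's entry is its mean residence time, 2.5 h, and its row holds exactly at steady state. In the closed flask, B rises about steadily from zero, and intermediate A delays it little, its half-life by step 3 being 0.30 h, shorter than the run. So the mean age there is half the time, and the tank's ratio is twice the flask's. The tube's row is the same, since each slice of plug flow is a closed flask of that age. In south-west the dose enters on average 0.625 h late, so I halved the shorter time, and that ratio came out lower than the closed flask's.

The relaxation half-life of starting material and side product, 0.154 h, is short against the run, so I set side product at 0.21 times starting material in each vessel. I took that denominator as similar throughout. I did not reckon how much B stands in each vessel, so the order rested on the ratios: I committed to west, then north-west equal with north-east, then south-west, and to no percentages.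

The forecast named west, with 19% there, 11.9% in north-west, 11.9% in north-east and 6.1% in south-west, holding that “the long residence-time tail of the stirred tank gives it the most target”. Its order was mine.

The simulation gave west at 19.0%, with 11.9% in north-west, 11.9% in north-east and 7.06% in south-west. West ended with 8.50% of intermediate B, so 0.405 puts its target at 3.44% of the charge. In south-west at 2.50 h, target stood at 1.28% beside 8.35% of B, a reading of 0.153 against the 0.152 from the table.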